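The target is C2-symmetric: two identical 3-methylquinolizidin-2-one units (rings A and B around N5) are joined head to tail, C9 of each to C1 of the other, by two pentamethylene tethers in a 16-membered carbocycle. The two tether bonds between the first and second carbon counted from C9 are therefore equivalent, and the route cuts both. One enantiopure monomer, a 9-vinyl-1-(pent-4-enyl)quinolizidinone, is cyclodimerised by olefin metathesis: cross-metathesis makes one of these bonds, ring-closing metathesis of the linear dimer makes the other and closes the macrocycle. Hydrogenation then gives the target. The monomer is built by sulfinimine Mannich chemistry and a formaldehyde Mannich ring closure.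

Key step: step 10

Remark 1: the carbon that becomes C1 is introduced racemic in step 1 and stays an epimer pair until step 9, where it equilibrates next to the ketone; the SMILES of these intermediates carry no descriptor at that carbon.
Remark 2: the olefins formed in step 10 are expected as E/Z mixtures and are drawn without geometry; step 11 removes them.
Remark 3: the facial sense of step 5 is taken as the one established for acetate enolate additions to aldimines with (S)-configured sulfinyl sulfur (N, imine substituent, CH2CO2Me clockwise with H away).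

Step 1
Reactants: 1 ethyl 3-oxopentanoate; 2 5-bromopent-1-ene
Product: 3 ethyl 2-propanoylhept-6-enoate (racemic)
Conditions: K2CO3, NaI (cat.), acetone, reflux
Reagents that add atoms: none
Why: C-alkylation of the β-keto ester enolate with a primary bromide (acetoacetic ester alkylation) should install the pentenyl chain; the new centre is racemic and is equilibrated later as C1.

Step 2
Reactants: 3 ethyl 2-propanoylhept-6-enoate
Product: 4 ethyl 2-(2-ethyl-1,3-dioxolan-2-yl)hept-6-enoate (racemic)
Conditions: HOCH2CH2OH, p-TsOH·H2O (cat.), toluene, reflux, Dean–Stark trap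
Reagents that add atoms: ethane-1,2-diol, OCCO
Why: Acid-catalysed ketalisation with azeotropic removal of water should mask the ketone as a dioxolane that survives hydride, enolate and ylide chemistry and falls off with acid in step 9.

Step 3
Reactants: 4 ethyl 2-(2-ethyl-1,3-dioxolan-2-yl)hept-6-enoate
Product: 5 2-(2-ethyl-1,3-dioxolan-2-yl)hept-6-enal (racemic)
Conditions: iBu2AlH (1.05 equiv), CH2Cl2, −78 °C; aq. potassium sodium tartrate
Reagents that add atoms: none
Why: Partial reduction of the ester stops at the aldehyde because the tetrahedral aluminium hemiacetal is stable at −78 °C and collapses only on work-up.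

Step 4
Reactants: 5 2-(2-ethyl-1,3-dioxolan-2-yl)hept-6-enal; 6 (S)-2-methylpropane-2-sulfinamide
Product: 7 (S,E)-N-[2-(2-ethyl-1,3-dioxolan-2-yl)hept-6-en-1-ylidene]-2-methylpropane-2-sulfinamide
Conditions: Ti(OEt)4 (2 equiv), THF, rt
Reagents that add atoms: none
Why: Lewis-acid-mediated condensation of the aldehyde with the sulfinamide (water scavenged by the titanium alkoxide) should give the E-configured N-sulfinyl aldimine without touching the sulfur stereocentre.

Step 5
Reactants: 7 N-sulfinyl aldimine; 8 methyl acetate
Product: 9 methyl (3R)-3-{[(S)-tert-butylsulfinyl]amino}-4-(2-ethyl-1,3-dioxolan-2-yl)non-8-enoate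
Conditions: LiN(iPr)2, 8, THF, −78 °C; ClTi(OiPr)3 (2 equiv); then 7, −78 °C
Reagents that add atoms: none
Why: Sulfinimine Mannich addition of the titanium ester enolate through a closed six-membered transition state in which the metal is held by the sulfinyl group, so that the (S)-sulfur should direct attack to the imine face giving the (3R)-amine (the future C9a); the neighbouring racemic centre only adds an epimer pair.

Step 6
Reactants: 9 β-sulfinylamino ester; 10 1-chloro-3-iodopropane
Product: 11 methyl (2S,3S)-3-{[(S)-tert-butylsulfinyl]amino}-2-(3-chloropropyl)-4-(2-ethyl-1,3-dioxolan-2-yl)non-8-enoate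
Conditions: LiN(iPr)2 (2.2 equiv), THF, −78 → −40 °C; then 10, DMPU, −78 → −20 °C
Reagents that add atoms: none
Why: Alkylation of the N,O-dilithio dianion of the β-amino ester, whose lithium-bridged chelate should be attacked by the iodide terminus on the face away from the C3 substituent to give the 2,3-anti product (future C9 set relative to C9a); the chloride is left for step 7.

Step 7
Reactants: 11 anti-2-(3-chloropropyl)-3-sulfinylamino ester
Product: 12 methyl (2S,3S)-1-[(S)-tert-butylsulfinyl]-2-[1-(2-ethyl-1,3-dioxolan-2-yl)hex-5-en-1-yl]piperidine-3-carboxylate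
Conditions: NaH (1.1 equiv), NaI (cat.), DMF, 0 °C → rt
Reagents that add atoms: none
Why: Intramolecular SN2 N-alkylation (6-exo-tet) of the sodium sulfinamide should close ring B without touching a stereocentre and turn the anti relationship into the 2,3-cis piperidine.

Step 8
Reactants: 12 cis-piperidine ester
Product: 14 (2R,3R)-1-[(S)-tert-butylsulfinyl]-3-ethenyl-2-[1-(2-ethyl-1,3-dioxolan-2-yl)hex-5-en-1-yl]piperidine, via piperidine-3-carbaldehyde 13 (not isolated)
Conditions: iBu2AlH (1.1 equiv), CH2Cl2, −78 °C; then Ph3P=CH2 (from Ph3PCH3Br, KN(SiMe3)2, THF), −78 °C → rt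
Reagents that add atoms: methyltriphenylphosphonium bromide, C[P+](c1ccccc1)(c1ccccc1)c1ccccc1.[Br-]
Why: One-pot ester reduction and Wittig methylenation, in which the aluminium hemiacetal should release the aldehyde only in the presence of the ylide, limiting epimerisation of the cis C3 centre; sulfinamide and ketal are inert to both reagents.

Step 9
Reactants: 14 N-sulfinyl 3-vinylpiperidine ketal
Product: 16 (1R,3S,9R,9aR)-9-ethenyl-3-methyl-1-(pent-4-en-1-yl)octahydro-2H-quinolizin-2-one, via amino ketone 15 (not isolated)
Conditions: 1 M aq. HCl (2.5 equiv), THF, 40 °C; then 37% aq. CH2O (1.5 equiv), 55 °C; cold aq. K2CO3 work-up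
Reagents that add atoms: formaldehyde, C=O; water, O
Why: Acid should remove the sulfinyl group and the ketal, and the secondary ammonium salt then undergoes an intramolecular Mannich reaction with formaldehyde (6-endo attack of the ketone enol carbon C3 on the N-methylene iminium) that closes ring A; C3 and C1 equilibrate through the enol to the all-equatorial trans-quinolizidinone, while C9 and C9a are held because the protonated nitrogen cannot undergo retro-Michael cleavage.

Step 10
Reactants: 16 9-vinyl-1-(pent-4-enyl)quinolizidinone (two molecules)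
Product: 18 16-membered head-to-tail cyclodimer diene with each unit (1R,3S,9R,9aR), via linear head-to-tail dimer 17 (not isolated)
Conditions: (1S)-camphor-10-sulfonic acid (1.05 equiv), CH2Cl2 (5 mM), RuCl2(=CHPh)(PCy3)(H2IMes) (second-generation Grubbs catalyst, 2 × 5 mol%), 40 °C, Ar purge; aq. NaHCO3 wash
Reagents that add atoms: none
Why: Cross-metathesis followed by ring-closing metathesis: the ruthenium alkylidene loads on the unhindered pentenyl terminus of one ammonium salt and engages the C9 vinyl group of a second molecule to give linear dimer 17, and the same pairing of the two remaining termini closes the ring by forming the second, symmetry-equivalent CH=CH bond between the tether carbon on C9 and its neighbour (the former C4 of the pentenyl chain on C1 of the other unit). The closest known reaction type is the head-to-tail metathesis cyclodimerisation of α,ω-dienes used for C2-symmetric macrodiolides and cyclophanes. The only ring closed is the 16-membered carbocycle, by macrocyclic ring-closing metathesis of the two olefin termini of 17 with loss of ethene. No stereocentre is created; C1, C3, C9 and C9a are spectators and the geometry of the new olefins is erased in step 11. The step needs head-to-tail over head-to-head pairing and dimer over eight-membered self-closure or oligomers: two α-branched C9 vinyl groups hardly couple with each other while pentenyl homodimers re-enter by secondary metathesis, the bridged cyclooctene is strained and reopens, and the 16-membered ring is the first strain-free cycle at this dilution. N-protonation keeps the amine off ruthenium and blocks retro-Mannich epimerisation.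

Step 11
Reactants: 18 macrocyclic diene
Product: 19 target, C2-symmetric bis-quinolizidinone macrocycle with each unit (1R,3S,9S,9aR)
Conditions: H2 (1 atm), Pd/C, EtOAc, rt
Reagents that add atoms: none
Why: Heterogeneous hydrogenation of the two disubstituted olefins (both geometries converge) should leave the ketones, the tertiary amines and all eight stereocentres untouched.

Compound list
1 | ethyl 3-oxopentanoate | CCC(=O)CC(=O)OCC | starting material
2 | 5-bromopent-1-ene | C=CCCCBr | starting material
3 | ethyl 2-propanoylhept-6-enoate (racemic) | CCC(=O)C(CCCC=C)C(=O)OCC | intermediate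
4 | ethyl 2-(2-ethyl-1,3-dioxolan-2-yl)hept-6-enoate (racemic) | CCOC(=O)C(CCCC=C)C1(CC)OCCO1 | intermediate
5 | 2-(2-ethyl-1,3-dioxolan-2-yl)hept-6-enal (racemic) | O=CC(CCCC=C)C1(CC)OCCO1 | intermediate
6 | (S)-2-methylpropane-2-sulfinamide | CC(C)(C)[S@@](N)=O | starting material
7 | (S,E)-N-[2-(2-ethyl-1,3-dioxolan-2-yl)hept-6-en-1-ylidene]-2-methylpropane-2-sulfinamide (C2 epimer pair) | CC(C)(C)[S@](=O)/N=C/C(CCCC=C)C1(CC)OCCO1 | intermediate
8 | methyl acetate | COC(C)=O | starting material
9 | methyl (3R)-3-{[(S)-tert-butylsulfinyl]amino}-4-(2-ethyl-1,3-dioxolan-2-yl)non-8-enoate (C4 epimer pair) | COC(=O)C[C@@H](N[S@@](=O)C(C)(C)C)C(CCCC=C)C1(CC)OCCO1 | intermediate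
10 | 1-chloro-3-iodopropane | ClCCCI | starting material
11 | methyl (2S,3S)-3-{[(S)-tert-butylsulfinyl]amino}-2-(3-chloropropyl)-4-(2-ethyl-1,3-dioxolan-2-yl)non-8-enoate (2,3-anti; C4 epimer pair) | COC(=O)[C@@H](CCCCl)[C@@H](N[S@@](=O)C(C)(C)C)C(CCCC=C)C1(CC)OCCO1 | intermediate
12 | methyl (2S,3S)-1-[(S)-tert-butylsulfinyl]-2-[1-(2-ethyl-1,3-dioxolan-2-yl)hex-5-en-1-yl]piperidine-3-carboxylate (2,3-cis) | COC(=O)[C@H]1CCCN([S@@](=O)C(C)(C)C)[C@H]1C(CCCC=C)C2(CC)OCCO2 | intermediate
13 | (2R,3S)-1-[(S)-tert-butylsulfinyl]-2-[1-(2-ethyl-1,3-dioxolan-2-yl)hex-5-en-1-yl]piperidine-3-carbaldehyde | O=C[C@H]1CCCN([S@@](=O)C(C)(C)C)[C@H]1C(CCCC=C)C2(CC)OCCO2 | intermediate (not isolated)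
14 | (2R,3R)-1-[(S)-tert-butylsulfinyl]-3-ethenyl-2-[1-(2-ethyl-1,3-dioxolan-2-yl)hex-5-en-1-yl]piperidine | C=C[C@H]1CCCN([S@@](=O)C(C)(C)C)[C@H]1C(CCCC=C)C2(CC)OCCO2 | intermediate
15 | 4-[(2R,3R)-3-ethenylpiperidin-2-yl]non-8-en-3-one (C4 epimer pair, formed as hydrochloride) | CCC(=O)C(CCCC=C)[C@@H]1NCCC[C@@H]1C=C | intermediate (not isolated)
16 | (1R,3S,9R,9aR)-9-ethenyl-3-methyl-1-(pent-4-en-1-yl)octahydro-2H-quinolizin-2-one | C[C@H]1CN2CCC[C@H](C=C)[C@@H]2[C@@H](CCCC=C)C1=O | intermediate
17 | linear head-to-tail dimer: C9 of one unit joined by CH=CH(CH2)3 to C1 of the other; one free vinyl, one free pentenyl | C[C@H]1CN2CCC[C@H](C=CCCC[C@@H]3[C@H]4[C@@H](C=C)CCCN4C[C@H](C)C3=O)[C@@H]2[C@@H](CCCC=C)C1=O | intermediate (not isolated)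
18 | 16-membered head-to-tail cyclodimer diene, each unit (1R,3S,9R,9aR), CH=CH between tether carbons 1 and 2 counted from C9 | C[C@H]1CN2CCC[C@@H]3C=CCCC[C@H]4C(=O)[C@@H](C)CN5CCC[C@H](C=CCCC[C@@H](C1=O)[C@@H]32)[C@H]45 | intermediate
19 | target, each quinolizidinone unit (1R,3S,9S,9aR) | C[C@H]1CN2CCC[C@@H]3CCCCC[C@H]4C(=O)[C@@H](C)CN5CCC[C@H](CCCCC[C@@H](C1=O)[C@@H]32)[C@H]45 | target

Total step count: 11. Longest linear sequence: 11 steps (all building blocks are commercial).

Steps most likely to fail

Step 10. The ruthenium carbene may be deactivated by the amine, or the monomer may close on itself to the bridged eight-membered ring or grow into oligomers instead of pairing head to tail. The fallback moves the macrocyclisation ahead of ring A. It sets out from 14, which has no basic nitrogen and no ketone. Cyclodimerisation with RuCl2(=CH-C6H4-2-OiPr)(H2IMes) (second-generation Hoveyda–Grubbs catalyst) in CH2Cl2 at 5 mM and 40 °C should give the macrocyclic bis-sulfinamide bis-ketal diene F1. Aqueous HCl in THF then frees the macrocyclic bis(amino ketone) F2, and formaldehyde closes both A rings by twofold Mannich reaction. The route is rejoined at 18.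

Step 9. Once N5 carries the methylene iminium ion, the C9 vinyl group may engage it (cationic 2-aza-Cope shift or aza-Prins closure) and erode the C9/C9a configuration; retro-Mannich equilibration on prolonged heating is a second drain. The fallback carries an ethynyl group through the Mannich step instead of the vinyl group. It sets out from 12: iBu2AlH at −78 °C gives aldehyde 13, now isolated, and dimethyl (1-diazo-2-oxopropyl)phosphonate with K2CO3 in MeOH should give alkyne F3. The acid and formaldehyde sequence of step 9 then leads through amino ketone F4 to the 9-ethynylquinolizidinone F5. Semihydrogenation (H2, Pd/CaCO3 poisoned with Pb(OAc)2, quinoline, EtOAc) returns to 16.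

Step 8. The cis aldehyde may epimerise at C3 under the basic ylide, or the ester may be over-reduced. The fallback avoids the aldehyde altogether and sets out from 12. MeNH(OMe)·HCl with iPrMgCl (THF, −20 °C) should give Weinreb amide F6, and MeMgBr the methyl ketone F7. LiN(iPr)2 then PhNTf2 at −78 °C traps the kinetic methyl-side enolate as enol triflate F8. Reduction with Pd(OAc)2, PPh3, Bu3N and HCO2H (DMF, 60 °C) turns the triflate into the vinyl group and returns to 14.

Further compounds
F1 | step 10 | 16-membered head-to-tail cyclodimer diene of 14: two N-[(S)-tert-butylsulfinyl]piperidines, both ketones as dioxolanes (C1 epimers) | CCC1(OCCO1)C2CCCC=C[C@H]3CCCN([S@@](=O)C(C)(C)C)[C@H]3C(CCCC=C[C@H]4CCCN([S@@](=O)C(C)(C)C)[C@H]42)C5(CC)OCCO5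
F2 | step 10 | macrocyclic diene bis(amino ketone) (not isolated) | CCC(=O)C1CCCC=C[C@H]2CCCN[C@H]2C(CCCC=C[C@H]3CCCN[C@H]31)C(=O)CC
F3 | step 9 | (2R,3R)-1-[(S)-tert-butylsulfinyl]-3-ethynyl-2-[1-(2-ethyl-1,3-dioxolan-2-yl)hex-5-en-1-yl]piperidine | C#C[C@H]1CCCN([S@@](=O)C(C)(C)C)[C@H]1C(CCCC=C)C2(CC)OCCO2
F4 | step 9 | 4-[(2R,3R)-3-ethynylpiperidin-2-yl]non-8-en-3-one (not isolated) | CCC(=O)C(CCCC=C)[C@@H]1NCCC[C@@H]1C#C
F5 | step 9 | (1R,3S,9R,9aR)-9-ethynyl-3-methyl-1-(pent-4-en-1-yl)octahydro-2H-quinolizin-2-one | C[C@H]1CN2CCC[C@H](C#C)[C@@H]2[C@@H](CCCC=C)C1=O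
F6 | step 8 | (2S,3S)-1-[(S)-tert-butylsulfinyl]-2-[1-(2-ethyl-1,3-dioxolan-2-yl)hex-5-en-1-yl]-N-methoxy-N-methylpiperidine-3-carboxamide | CON(C)C(=O)[C@H]1CCCN([S@@](=O)C(C)(C)C)[C@H]1C(CCCC=C)C2(CC)OCCO2
F7 | step 8 | 1-{(2R,3S)-1-[(S)-tert-butylsulfinyl]-2-[1-(2-ethyl-1,3-dioxolan-2-yl)hex-5-en-1-yl]piperidin-3-yl}ethan-1-one | CC(=O)[C@H]1CCCN([S@@](=O)C(C)(C)C)[C@H]1C(CCCC=C)C2(CC)OCCO2
F8 | step 8 | 1-{(2R,3S)-1-[(S)-tert-butylsulfinyl]-2-[1-(2-ethyl-1,3-dioxolan-2-yl)hex-5-en-1-yl]piperidin-3-yl}ethenyl trifluoromethanesulfonate | C=C(OS(=O)(=O)C(F)(F)F)[C@H]1CCCN([S@@](=O)C(C)(C)C)[C@H]1C(CCCC=C)C2(CC)OCCO2
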